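**Retrosynthetic overview**

1. Target 16 comes from its tetra-O-benzyl ether 15 by hydrogenolysis. 15 comes from the spiro selenide 14 by a radical 1,2-acyl migration (Dowd–Beckwith type) that contracts a seven-membered ring.
2. Enabling feature: the 1,4-diketone C-4(=O)–C-3–C-3″–C-4″(=O) joining rings C and C″, with C-3 also bonded to the O-1–C-2 carbon. In 14 both aroyl carbons (C-4 and C-4″) sit on C-3″ (spiro 1,3-diketone), and ring C is a 1-benzoxepin-5-one (O-1, C-2, C-3, C-3″, C-4, C-4a, C-8a). A radical at C-3 takes C-4 over from C-3″, which leaves the ring, giving the chromanone (O-1, C-2, C-3, C-4, C-4a, C-8a).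
3. 14 comes from phenol-alkene 13 by enantioselective 7-endo selenoetherification (O-1–C-2 bond, radical handle at C-3). 13 comes from the dienolate of enone 9 and benzodioxinone 11 (C-3″–C-4 bond, O-1 unveiled).
4. 9 comes from (2S)-flavanone 4 and aldehyde 5 by aldol condensation. 4 comes from chromone 2 and boronic acid 3 by asymmetric conjugate addition (sets C-2″).
5. Ring order: rings A and A″ come with 1 and 10; ring C″ is present from 1 (its aryl group enters in step 2); the oxepinone ring closes in step 6 and is contracted to ring C in step 7.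

Key step: step 7

Assumption: the ligand of step 2 and the catalyst of step 6 are used as the enantiomers that deliver the configurations drawn; in the discussion atoms carry target numbering (C-2/C-3/C-4 for the trans unit with ring C, C-2″/C-3″/C-4″ for the cis unit with ring C″).

**Step 1**
Reactants: 1 5,7-dihydroxy-4H-chromen-4-one
Product: 2 5,7-bis(benzyloxy)-4H-chromen-4-one
Conditions: BnBr (2.5 equiv), K2CO3, DMF, 70 °C
Reagents that add atoms: benzyl bromide, BrCc1ccccc1
Why: Williamson ether synthesis on both phenols (the chelated 5-OH needs warm DMF) gives benzyl ethers that survive the enolate, selenium and tin chemistry and are removed together in step 8; no stereocentre is formed.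

**Step 2**
Reactants: 2 5,7-bis(benzyloxy)-4H-chromen-4-one; 3 (4-methoxyphenyl)boronic acid
Product: 4 (2S)-5,7-bis(benzyloxy)-2-(4-methoxyphenyl)chroman-4-one
Conditions: Pd(OCOCF3)2 (5 mol %), t-BuPyOx (6 mol %), NH4PF6 (30 mol %), H2O (5 equiv), ClCH2CH2Cl, 60 °C
Reagents that add atoms: none
Why: Palladium-catalysed asymmetric conjugate addition of an arylboronic acid to a chromone (a known flavanone synthesis) sets C-2″ (2S) by ligand control of the face of aryl transfer, and protonation of the palladium enolate by water releases the ketone.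

**Step 3**
Reactants: 4 (2S)-5,7-bis(benzyloxy)-2-(4-methoxyphenyl)chroman-4-one; 5 (4-methoxyphenyl)acetaldehyde
Product: 9 (2R,3E)-5,7-bis(benzyloxy)-2-(4-methoxyphenyl)-3-[2-(4-methoxyphenyl)ethylidene]chroman-4-one, via lithium enolate 6 (not isolated), via lithium aldolate 7 (not isolated), via mesylate 8 (not isolated)
Conditions: LiN(SiMe3)2 (1.05 equiv), THF, −78 °C; 5, −78 °C; then CH3SO2Cl, Et3N, −78 to 0 °C
Reagents that add atoms: none
Why: Directed aldol addition of the lithium enolate at −78 °C (cold enough to prevent retro-oxa-Michael opening, so C-2″ is kept) and E1cB elimination of the mesylate give the exocyclic enone, whose transient C-3″ and carbinol centres and alkene geometry do not matter because they are re-hybridised in step 5.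

**Step 4**
Reactants: 10 5,7-dihydroxy-2,2-dimethyl-4H-1,3-benzodioxin-4-one
Product: 11 5,7-bis(benzyloxy)-2,2-dimethyl-4H-1,3-benzodioxin-4-one
Conditions: BnBr (2.5 equiv), K2CO3, DMF, 70 °C
Reagents that add atoms: benzyl bromide, BrCc1ccccc1
Why: Williamson ether synthesis as in step 1; no stereocentre is involved.

**Step 5**
Reactants: 9 (2R,3E)-5,7-bis(benzyloxy)-2-(4-methoxyphenyl)-3-[2-(4-methoxyphenyl)ethylidene]chroman-4-one; 11 5,7-bis(benzyloxy)-2,2-dimethyl-4H-1,3-benzodioxin-4-one
Product: 13 (2R,3S)-5,7-bis(benzyloxy)-3-[2,4-bis(benzyloxy)-6-hydroxybenzoyl]-2-(4-methoxyphenyl)-3-[(E)-2-(4-methoxyphenyl)ethenyl]chroman-4-one, via lithium dienolate 12 (not isolated)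
Conditions: LiN(SiMe3)2 (1.1 equiv), THF, −78 °C; 11, −78 to −20 °C; then AcOH
Reagents that add atoms: none
Why: γ-Deprotonation gives the extended lithium dienolate, which is C-acylated at its α-carbon (C-3″, the usual site for lithium dienolates) by the benzodioxinone, a known enolate acylating agent that releases acetone and unveils the ortho-phenol (O-1), so the C-3″–C-4 bond and the 1,3-diketone form in one operation; the aroyl group should enter anti to the C-2″ aryl group, but this quaternary centre is erased in step 7.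

**Step 6**
Reactants: 13 (2R,3S)-5,7-bis(benzyloxy)-3-[2,4-bis(benzyloxy)-6-hydroxybenzoyl]-2-(4-methoxyphenyl)-3-[(E)-2-(4-methoxyphenyl)ethenyl]chroman-4-one
Product: 14 (2R,3S,4S,2′R)-6,8,5′,7′-tetrakis(benzyloxy)-2,2′-bis(4-methoxyphenyl)-3-(phenylselanyl)-2,3-dihydrospiro[1-benzoxepine-4,3′-chromane]-4′,5-dione
Conditions: N-(phenylseleno)phthalimide (1.2 equiv), chiral BINAM-derived thiophosphoramide Lewis base (10 mol %), CH3SO3H (0.2 equiv), CH2Cl2, −40 °C
Reagents that add atoms: N-(phenylseleno)phthalimide, O=C1c2ccccc2C(=O)N1[Se]c1ccccc1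
Why: Lewis-base-catalysed enantioselective selenoetherification, in which the catalyst-bound PhSe+ selects the alkene face and the phenol opens the seleniranium ion anti at the 4-methoxybenzylic carbon (Markovnikov, 7-endo), sets C-2 with the configuration that is 2S in the target and places the C-3 selenide as radical precursor; a C-2 epimer would be a separable diastereomer because C-2″ is already fixed.

**Step 7**
Reactants: 14 (2R,3S,4S,2′R)-6,8,5′,7′-tetrakis(benzyloxy)-2,2′-bis(4-methoxyphenyl)-3-(phenylselanyl)-2,3-dihydrospiro[1-benzoxepine-4,3′-chromane]-4′,5-dione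
Product: 15 (2S,3R,2″S,3″S)-5,5″,7,7″-tetrakis(benzyloxy)-4′,4‴-dimethoxy-3,3″-biflavanone
Conditions: Bu3SnH (1.3 equiv, syringe pump), Et3B (0.3 equiv), air, toluene, −20 °C
Reagents that add atoms: none
Why: Bu3Sn• abstracts the phenylselanyl group, the C-3 radical adds 3-exo-trig to the oxepinone carbonyl C-4, and the cyclopropyloxy radical opens by β-scission of the C-3″–C-4 bond, so the aroyl carbon moves from C-3″ to C-3, the seven-membered ring contracts to ring C, and the tertiary α-keto radical left at C-3″ is reduced by Bu3SnH. The closest known reaction type is the Dowd–Beckwith 1,2-acyl migration of β-dicarbonyl radicals, run here in the ring-contracting sense because it turns a secondary alkyl radical into a stabilised α-keto radical and a 1,3- into a 1,4-diketone. Ring C is closed by the 3-exo-trig attack followed by fragmentation (net transannular C-3–C-4 bond formation). C-3 is controlled by the resident C-2 centre: the acyl carbon should reach the face of the C-3 radical that keeps the C-2 anisyl group anti to the bulky spiro carbon, giving the 2,3-trans (2S,3R) unit; C-3″ is controlled by the resident C-2″ centre, whose aryl group sits pseudo-axial beside the planar radical so that hydrogen is delivered anti to it, giving the 2″,3″-cis (2″S,3″S) unit. The step is stereoconvergent, since the configurations at the selenium-bearing carbon and at the spiro carbon are erased. It needs migration of the oxepinone acyl group rather than the chromanone acyl group and an acyl shift faster than β-scission of the C-2–O-1 bond or direct reduction; strain release (seven to six) with formation of a planar conjugated chromanone, low temperature and slow addition of Bu3SnH should secure this.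

**Step 8**
Reactants: 15 (2S,3R,2″S,3″S)-5,5″,7,7″-tetrakis(benzyloxy)-4′,4‴-dimethoxy-3,3″-biflavanone
Product: 16 (2S,3R,2″S,3″S)-5,5″,7,7″-tetrahydroxy-4′,4‴-dimethoxy-3,3″-biflavanone (target)
Conditions: H2 (1 atm), 10% Pd/C, EtOAc–THF, 23 °C
Reagents that add atoms: none
Why: Hydrogenolysis of the four benzyl ethers over palladium under neutral conditions leaves the aryl methyl ethers, both ketones and the base-sensitive 2″,3″-cis unit untouched, so no stereocentre is scrambled.

**Compound list**

1 | 5,7-dihydroxy-4H-chromen-4-one | O=C1C=COc2cc(O)cc(O)c12 | starting material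
2 | 5,7-bis(benzyloxy)-4H-chromen-4-one | O=C1C=COc2cc(OCc3ccccc3)cc(OCc3ccccc3)c12 | intermediate
3 | (4-methoxyphenyl)boronic acid | COc1ccc(B(O)O)cc1 | starting material
4 | (2S)-5,7-bis(benzyloxy)-2-(4-methoxyphenyl)chroman-4-one | O=C1C[C@@H](c2ccc(OC)cc2)Oc2cc(OCc3ccccc3)cc(OCc3ccccc3)c12 | intermediate
5 | (4-methoxyphenyl)acetaldehyde | COc1ccc(CC=O)cc1 | starting material
6 | lithium enolate of 4 (lithium (2S)-5,7-bis(benzyloxy)-2-(4-methoxyphenyl)-2H-chromen-4-olate) | [Li+].[O-]C1=C[C@@H](c2ccc(OC)cc2)Oc2cc(OCc3ccccc3)cc(OCc3ccccc3)c12 | intermediate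
7 | lithium aldolate of 4 with 5 (mixture of isomers at C-3 and at the carbinol carbon; C-2 as in 4) | [Li+].[O-]C(Cc1ccc(OC)cc1)C1C(=O)c2c(OCc3ccccc3)cc(OCc3ccccc3)cc2O[C@@H]1c1ccc(OC)cc1 | intermediate
8 | methanesulfonate of the aldol (same isomer mixture; C-2 as in 4) | CS(=O)(=O)OC(Cc1ccc(OC)cc1)C1C(=O)c2c(OCc3ccccc3)cc(OCc3ccccc3)cc2O[C@@H]1c1ccc(OC)cc1 | intermediate
9 | (2R,3E)-5,7-bis(benzyloxy)-2-(4-methoxyphenyl)-3-[2-(4-methoxyphenyl)ethylidene]chroman-4-one (C-2 spatially as in 4; the descriptor changes by priority only) | COc1ccc(C/C=C2/C(=O)c3c(OCc4ccccc4)cc(OCc4ccccc4)cc3O[C@@H]2c2ccc(OC)cc2)cc1 | intermediate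
10 | 5,7-dihydroxy-2,2-dimethyl-4H-1,3-benzodioxin-4-one | CC1(C)OC(=O)c2c(O)cc(O)cc2O1 | starting material
11 | 5,7-bis(benzyloxy)-2,2-dimethyl-4H-1,3-benzodioxin-4-one | CC1(C)OC(=O)c2c(OCc3ccccc3)cc(OCc3ccccc3)cc2O1 | intermediate
12 | lithium dienolate of 9 (C-2 unchanged; new alkene E) | [Li+].[O-]C1=C(/C=C/c2ccc(OC)cc2)[C@@H](c2ccc(OC)cc2)Oc2cc(OCc3ccccc3)cc(OCc3ccccc3)c12 | intermediate
13 | (2R,3S)-5,7-bis(benzyloxy)-3-[2,4-bis(benzyloxy)-6-hydroxybenzoyl]-2-(4-methoxyphenyl)-3-[(E)-2-(4-methoxyphenyl)ethenyl]chroman-4-one (aroyl group trans to the C-2 aryl group) | O=C1c2c(OCc3ccccc3)cc(OCc3ccccc3)cc2O[C@H](c2ccc(OC)cc2)[C@@]1(/C=C/c1ccc(OC)cc1)C(=O)c1c(O)cc(OCc2ccccc2)cc1OCc1ccccc1 | intermediate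
14 | (2R,3S,4S,2′R)-6,8,5′,7′-tetrakis(benzyloxy)-2,2′-bis(4-methoxyphenyl)-3-(phenylselanyl)-2,3-dihydrospiro[1-benzoxepine-4,3′-chromane]-4′,5-dione (O-1 and Se anti; spiro carbon = C-3″; oxepine C-2 spatially as C-2 of 15) | COc1ccc(cc1)[C@H]2Oc3cc(OCc4ccccc4)cc(OCc4ccccc4)c3C(=O)[C@]4(C(=O)c5c(OCc6ccccc6)cc(OCc6ccccc6)cc5O[C@@H]4c4ccc(OC)cc4)[C@@H]2[Se]c2ccccc2 | intermediate
15 | (2S,3R,2″S,3″S)-5,5″,7,7″-tetrakis(benzyloxy)-4′,4‴-dimethoxy-3,3″-biflavanone | COc1ccc([C@H]2Oc3cc(OCc4ccccc4)cc(OCc4ccccc4)c3C(=O)[C@@H]2[C@@H]2C(=O)c3c(OCc4ccccc4)cc(OCc4ccccc4)cc3O[C@@H]2c2ccc(OC)cc2)cc1 | intermediate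
16 | (2S,3R,2″S,3″S)-5,5″,7,7″-tetrahydroxy-4′,4‴-dimethoxy-3,3″-biflavanone | COc1ccc([C@H]2Oc3cc(O)cc(O)c3C(=O)[C@@H]2[C@@H]2C(=O)c3c(O)cc(O)cc3O[C@@H]2c2ccc(OC)cc2)cc1 | target

**Step count and risks**

Total step count: 8. Longest linear sequence: 7 steps (steps 1, 2, 3, 5, 6, 7, 8).

Steps most likely to fail:

1. Step 7. The C-3 radical may reopen the oxepinone by β-scission of the C-2–O-1 bond, or take over the chromanone acyl carbon C-4″ instead of C-4, and the closing hydrogen-atom transfer (or the acyl transfer) may be poorly face-selective. The fallback sets out from 4 and comes back at 15. Enolate 6 (LiN(SiMe3)2, THF, −78 °C) is oxidised with CuCl2 (oxidative enolate homocoupling, each C–C bond formed anti to the neighbouring aryl group). Brief equilibration with DBU funnels the diastereomers, and equally any C-3/C-3″ mixture obtained from step 7, into the C2-symmetric 2,3-trans/2″,3″-trans dimer (2S,3R,2″S,3″R)-5,5″,7,7″-tetrakis(benzyloxy)-4′,4‴-dimethoxy-3,3″-biflavanone F1. One equivalent of LiN(SiMe3)2 at −78 °C gives the lithium mono-enolate F2 (the two ketones are equivalent). Kinetic protonation with acetic acid anti to the adjacent aryl group creates the cis unit and gives 15.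

2. Step 6. The selenium may be delivered with low facial selectivity (erosion by selenium transfer between alkenes), or the phenol may close 6-exo at C-3. The fallback sets out from 13 and comes back at 15. 13 is cyclised with a stoichiometric chiral selenium electrophile, 2-(1-hydroxypropyl)phenylselenenyl triflate (the enantiomer that sets C-2 as in 14; from the diselenide with Br2, then AgOSO2CF3, CH2Cl2, −78 °C), whose covalently bound stereocentre controls the face of selenium delivery (asymmetric selenocyclisation with a chiral arylselenium reagent). This gives the aryl selenide analogue of 14, F3, with diastereomers separable. F3 is submitted to the conditions of step 7 and gives 15.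

3. Step 5. The dienolate may be acylated on oxygen or at the γ-carbon, or may attack the electron-rich dioxinone carbonyl too slowly. The fallback sets out from 4 and comes back at 15, with the order of the two bond formations at C-3″ reversed. Enolate 6 is acylated with 11 (Claisen-type acylation, then AcOH) to the 3-aroylflavanone (2S)-5,7-bis(benzyloxy)-3-[2,4-bis(benzyloxy)-6-hydroxybenzoyl]-2-(4-methoxyphenyl)chroman-4-one F4. Its potassium diketonate (KOC(CH3)3, THF, −78 °C) is C-alkenylated with (E)-[2-(4-methoxyphenyl)ethenyl](phenyl)iodonium tetrafluoroborate (vinylation of a 1,3-dicarbonyl enolate, alkenyl group entering anti to the aryl group) to the C-3 epimer of 13, F5. The conditions of step 6 convert F5 into the spiro-carbon epimer of 14, F6, and the conditions of step 7 convert F6 into 15, because the configuration at C-3″ is erased there.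

Further compounds
F1 | step 7 | (2S,3R,2″S,3″R)-5,5″,7,7″-tetrakis(benzyloxy)-4′,4‴-dimethoxy-3,3″-biflavanone | COc1ccc([C@H]2Oc3cc(OCc4ccccc4)cc(OCc4ccccc4)c3C(=O)[C@@H]2[C@H]2C(=O)c3c(OCc4ccccc4)cc(OCc4ccccc4)cc3O[C@@H]2c2ccc(OC)cc2)cc1
F2 | step 7 | lithium mono-enolate of F1 | [Li+].COc1ccc([C@H]2Oc3cc(OCc4ccccc4)cc(OCc4ccccc4)c3C(=O)[C@@H]2C2=C([O-])c3c(OCc4ccccc4)cc(OCc4ccccc4)cc3O[C@@H]2c2ccc(OC)cc2)cc1
F3 | step 6 | analogue of 14 with a 2-(1-hydroxypropyl)phenylselanyl group at C-3 (the SMILES omits the configuration of this group's stereocentre) | COc1ccc(cc1)[C@H]2Oc3cc(OCc4ccccc4)cc(OCc4ccccc4)c3C(=O)[C@]4(C(=O)c5c(OCc6ccccc6)cc(OCc6ccccc6)cc5O[C@@H]4c4ccc(OC)cc4)[C@@H]2[Se]c2ccccc2C(O)CC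
F4 | step 5 | (2S)-5,7-bis(benzyloxy)-3-[2,4-bis(benzyloxy)-6-hydroxybenzoyl]-2-(4-methoxyphenyl)chroman-4-one (keto–enol mixture at C-3) | O=C1c2c(OCc3ccccc3)cc(OCc3ccccc3)cc2O[C@H](c2ccc(OC)cc2)C1C(=O)c1c(O)cc(OCc2ccccc2)cc1OCc1ccccc1
F5 | step 5 | C-3 epimer of 13 (styryl group trans to the C-2 aryl group) | O=C1c2c(OCc3ccccc3)cc(OCc3ccccc3)cc2O[C@H](c2ccc(OC)cc2)[C@]1(/C=C/c1ccc(OC)cc1)C(=O)c1c(O)cc(OCc2ccccc2)cc1OCc1ccccc1
F6 | step 5 | spiro-carbon epimer of 14 | COc1ccc(cc1)[C@H]2Oc3cc(OCc4ccccc4)cc(OCc4ccccc4)c3C(=O)[C@@]4(C(=O)c5c(OCc6ccccc6)cc(OCc6ccccc6)cc5O[C@@H]4c4ccc(OC)cc4)[C@@H]2[Se]c2ccccc2
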